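**Retrosynthetic overview**

1. Germacrane numbering: carbocycle C1–C10, methyl C14 on C10, methyl C15 on C4, butenolide O–C12(=O)–C11(C13H2OAc)=C7 fused at C6–C7. The C1–O–C10 oxirane is unmasked last from an (E)-C1=C10 alkene by peracid attack on the outer ring face (C1 and C10 set together, relayed from C6); both acetates come from silyl ethers.
2. The ten-membered carbocycle (second ring formed) is opened at C9–C10, an sp3–sp2 bond at the alkene oxidation level: one-pot hydroboration and intramolecular B-alkyl Suzuki–Miyaura coupling of a C9 borane with an (E)-C10 alkenyl iodide.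
3. Enabling feature: C10 is the methyl-bearing oxirane carbon, i.e. a latent (E)-alkenyl carbon, and C9 ends the two-carbon arm C8–C9 on the butenolide β-carbon C7, so it can be carried as a vinyl group on the butenolide ring; that flat ring and the (E)-C4=C5 alkene fold the chain.
4. The butenolide (first ring formed) arises in one operation from a propargylic alcohol (C6–OH, C7≡C11–C13) by hydroxyl-directed anti-addition of vinylmagnesium chloride and carboxylation; C6 is set by catalytic asymmetric alkynylation of an enal.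
5. C3 is set by catalytic asymmetric propargylation of (E)-4-acetoxy-2-methylbut-2-enal; the alkyne is then methylated, hydrozirconated and iodinated to the (E)-alkenyl iodide.

Key step: step 9

Remark: the sense of induction of (S)-TRIP (step 1) and (S,S)-ProPhenol (step 7) is assigned by analogy with the accepted models for alkenyl aldehydes (Si-face addition in both cases); should either prove opposite, the antipodal catalyst is used with no other change. TBS = tert-butyldimethylsilyl.

**Route**

Step 1
Reactants: 1 (E)-4-acetoxy-2-methylbut-2-enal; 2 allenylboronic acid pinacol ester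
Product: 3 (2E,4S)-4-hydroxy-3-methylhept-2-en-6-yn-1-yl acetate
Conditions: (S)-TRIP (5 mol %), 4 Å MS, toluene, −20 °C; aqueous work-up
Reagents that add atoms: none
Why: Chiral phosphoric acid-catalysed propargylboration (SE2' addition of the allenylboronate through a closed six-membered transition state organised by the phosphate) should deliver the propargyl group to the Si face of the aldehyde and set C3 as (S), the allylic acetate and the (E)-alkene being spectators.

Step 2
Reactants: 3 (2E,4S)-4-hydroxy-3-methylhept-2-en-6-yn-1-yl acetate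
Product: 4 (2E,4S)-4-[(tert-butyldimethylsilyl)oxy]-3-methylhept-2-en-6-yn-1-yl acetate
Conditions: TBSCl, imidazole, DMF, rt
Reagents that add atoms: tert-butyldimethylsilyl chloride, CC(C)(C)[Si](C)(C)Cl
Why: Standard silylation of a secondary allylic alcohol, which shields the C3 oxygen from the oxidation in step 6 and the Grignard reagent in step 8.

Step 3
Reactants: 4 (2E,4S)-4-[(tert-butyldimethylsilyl)oxy]-3-methylhept-2-en-6-yn-1-yl acetate
Product: 5 (2E,4S)-4-[(tert-butyldimethylsilyl)oxy]-3-methylhept-2-en-6-yn-1-ol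
Conditions: K2CO3, MeOH, 0 °C
Reagents that add atoms: none
Why: Base-catalysed transesterification (methanolysis) cleaves the primary allylic acetate, while the silyl ether and the terminal alkyne are stable.

Step 4
Reactants: 5 (2E,4S)-4-[(tert-butyldimethylsilyl)oxy]-3-methylhept-2-en-6-yn-1-ol
Product: 6 (2E,4S)-4-[(tert-butyldimethylsilyl)oxy]-3-methyloct-2-en-6-yn-1-ol
Conditions: n-BuLi (2.1 equiv), THF, −78 °C; MeI (1.1 equiv), −78 → 0 °C; aqueous work-up
Reagents that add atoms: iodomethane, CI
Why: Alkylation of the lithium acetylide of the alkoxide–acetylide dianion, in which C-methylation should prevail because a lithium alkoxide is a poor nucleophile towards MeI in THF without a polar cosolvent.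

Step 5
Reactants: 6 (2E,4S)-4-[(tert-butyldimethylsilyl)oxy]-3-methyloct-2-en-6-yn-1-ol
Product: 7 (2E,4S,6E)-4-[(tert-butyldimethylsilyl)oxy]-7-iodo-3-methylocta-2,6-dien-1-ol
Conditions: Cp2Zr(H)Cl (3 equiv), THF, 45 °C; then I2, 0 °C; aqueous work-up
Reagents that add atoms: iodine, II
Why: Hydrozirconation–iodination, in which Cp2Zr(H)Cl adds syn across the alkyne, excess reagent equilibrates zirconium to the less hindered methyl-bearing carbon, and iodinolysis with retention should give the (E)-alkenyl iodide with methyl and chain cis, as needed for the (E)-C1=C10 alkene.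

Step 6
Reactants: 7 (2E,4S,6E)-4-[(tert-butyldimethylsilyl)oxy]-7-iodo-3-methylocta-2,6-dien-1-ol
Product: 8 (2E,4S,6E)-4-[(tert-butyldimethylsilyl)oxy]-7-iodo-3-methylocta-2,6-dienal
Conditions: MnO2, CH2Cl2, rt
Reagents that add atoms: none
Why: MnO2 oxidation is selective for the primary allylic alcohol and should give the (E)-enal without touching the alkenyl iodide or the silyl ether.

Step 7
Reactants: 8 (2E,4S,6E)-4-[(tert-butyldimethylsilyl)oxy]-7-iodo-3-methylocta-2,6-dienal; 9 tert-butyldimethyl(prop-2-yn-1-yloxy)silane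
Product: 10 (4R,5E,7S,9E)-1,7-bis[(tert-butyldimethylsilyl)oxy]-10-iodo-6-methylundeca-5,9-dien-2-yn-4-ol
Conditions: (S,S)-ProPhenol (20 mol %), Me2Zn (3 equiv), Ph3PO (40 mol %), toluene, 4 °C; aqueous work-up
Reagents that add atoms: none
Why: Zinc–ProPhenol-catalysed asymmetric alkynylation of an enal, in which the dinuclear zinc catalyst should deliver the alkynylzinc to the Si face and set C6 as (R) under catalyst control, the remote C3 centre having no say.

Step 8
Reactants: 10 (4R,5E,7S,9E)-1,7-bis[(tert-butyldimethylsilyl)oxy]-10-iodo-6-methylundeca-5,9-dien-2-yn-4-ol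
Product: 13 (5R)-3-{[(tert-butyldimethylsilyl)oxy]methyl}-5-[(1E,3S,5E)-3-[(tert-butyldimethylsilyl)oxy]-6-iodo-2-methylhepta-1,5-dien-1-yl]-4-vinylfuran-2(5H)-one, via alkenylmagnesium chelate 11 (not isolated), via magnesium carboxylate 12 (not isolated)
Conditions: CH2=CHMgCl (5 equiv), THF–cyclohexane, 60 °C; then CO2 (1 atm), −20 °C → rt; 1 M HCl to pH 3, 0 °C
Reagents that add atoms: vinylmagnesium chloride, C=C[Mg]Cl; carbon dioxide, O=C=O
Why: Hydroxyl-directed anti-carbomagnesiation of a propargylic alcohol puts the vinyl group on the proximal alkyne carbon C7 and magnesium on C11 in a five-membered chelate, and carboxylation of that alkenylmagnesium followed by lactonisation of the cis hydroxy acid should give the butenolide with C6 untouched.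

Step 9
Reactants: 13 (5R)-3-{[(tert-butyldimethylsilyl)oxy]methyl}-5-[(1E,3S,5E)-3-[(tert-butyldimethylsilyl)oxy]-6-iodo-2-methylhepta-1,5-dien-1-yl]-4-vinylfuran-2(5H)-one
Product: 15 (6E,9S,10E,11aR)-9-[(tert-butyldimethylsilyl)oxy]-3-{[(tert-butyldimethylsilyl)oxy]methyl}-6,10-dimethyl-5,8,9,11a-tetrahydrocyclodeca[b]furan-2(4H)-one, via B-alkyl-9-BBN borane 14 (not isolated)
Conditions: 9-BBN (1.3 equiv), THF, 0 °C → rt; then syringe-pump addition (12 h) to Pd(dppf)Cl2 (20 mol %), AsPh3 (20 mol %), Cs2CO3 (3 equiv), DMF–THF–H2O, 45 °C, 1 mM final concentration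
Reagents that add atoms: none
Why: 9-BBN should hydroborate only the monosubstituted vinyl group of 13 and, for steric reasons, place boron on the terminal carbon C9 to give 14; base then forms the borate, zerovalent palladium inserts into the C10–I bond with retention, transfer of the primary alkyl group from boron gives an eleven-membered alkyl(alkenyl) palladacycle of divalent palladium, and reductive elimination forms C9–C10. The closest known reaction type is the macrocyclic B-alkyl Suzuki–Miyaura coupling of an alkyl-9-BBN with an (E)-trisubstituted alkenyl iodide, which is established for strained medium-ring (E)-cycloalkenes. One ring closes, the ten-membered carbocycle, by C(sp3)–C(sp2) reductive elimination with ring contraction from the palladacycle, the alkenyl carbon C10 ending inside the ring (endo). No stereocentre is created: the (E) geometry of C1=C10 is carried over unchanged from the iodide and later becomes the trans relationship of C1 and C10 in the oxirane. The step needs chemoselective hydroboration (the trisubstituted C4=C5 and C1=C10 alkenes, the tetrasubstituted C7=C11 alkene and the lactone carbonyl are far slower towards 9-BBN) and ring closure in preference to oligomerisation, which slow addition at high dilution and the chain folding imposed by the planar butenolide and the (E)-C4=C5 alkene should secure, while the wide-bite-angle dppf ligand suppresses β-hydride elimination.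

Step 10
Reactants: 15 (6E,9S,10E,11aR)-9-[(tert-butyldimethylsilyl)oxy]-3-{[(tert-butyldimethylsilyl)oxy]methyl}-6,10-dimethyl-5,8,9,11a-tetrahydrocyclodeca[b]furan-2(4H)-one
Product: 16 (6E,9S,10E,11aR)-9-hydroxy-3-(hydroxymethyl)-6,10-dimethyl-5,8,9,11a-tetrahydrocyclodeca[b]furan-2(4H)-one
Conditions: HF·pyridine, pyridine, THF, 0 °C → rt
Reagents that add atoms: none
Why: Fluoride-mediated desilylation under pyridine-buffered conditions should free both hydroxyls while avoiding acid-induced transannular cyclisation of the cyclodecadiene and base-induced epimerisation at C6.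

Step 11
Reactants: 16 (6E,9S,10E,11aR)-9-hydroxy-3-(hydroxymethyl)-6,10-dimethyl-5,8,9,11a-tetrahydrocyclodeca[b]furan-2(4H)-one
Product: 17 (6E,9S,10E,11aR)-9-acetoxy-3-(acetoxymethyl)-6,10-dimethyl-5,8,9,11a-tetrahydrocyclodeca[b]furan-2(4H)-one
Conditions: Ac2O, pyridine, DMAP (cat.), CH2Cl2, 0 °C
Reagents that add atoms: acetic anhydride, CC(=O)OC(C)=O
Why: DMAP-catalysed acylation should esterify the primary and the secondary allylic hydroxyl in one operation without affecting the stereocentres.

Step 12
Reactants: 17 (6E,9S,10E,11aR)-9-acetoxy-3-(acetoxymethyl)-6,10-dimethyl-5,8,9,11a-tetrahydrocyclodeca[b]furan-2(4H)-one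
Product: 18 (1R,3S,6R,10R)-3,13-diacetoxy-1,10-epoxygermacra-4E,7(11)-dien-12,6-olide
Conditions: mCPBA (1.05 equiv), NaHCO3, CH2Cl2, −20 → 0 °C
Reagents that add atoms: 3-chloroperoxybenzoic acid, OOC(=O)c1cccc(Cl)c1
Why: Prilezhaev epoxidation should take place only at the electron-rich C1=C10 alkene (C4=C5 is deactivated by two allylic acyloxy groups and C7=C11 is conjugated), stereospecifically give the trans oxirane, and set C1 and C10 as (R,R) because allylic 1,3-strain between C15 and the C6 substituents holds the two ring alkenes crossed with C14 and C15 on the same face, so that only the outer face of C1=C10 is open to the peracid.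

**Compound list**

1 | (E)-4-acetoxy-2-methylbut-2-enal | O=C/C(C)=C/COC(C)=O | starting material
2 | allenylboronic acid pinacol ester (4,4,5,5-tetramethyl-2-(propa-1,2-dien-1-yl)-1,3,2-dioxaborolane) | C=C=CB1OC(C)(C)C(C)(C)O1 | starting material
3 | (2E,4S)-4-hydroxy-3-methylhept-2-en-6-yn-1-yl acetate | C#CC[C@H](O)/C(C)=C/COC(C)=O | intermediate
4 | (2E,4S)-4-[(tert-butyldimethylsilyl)oxy]-3-methylhept-2-en-6-yn-1-yl acetate | C#CC[C@H](O[Si](C)(C)C(C)(C)C)/C(C)=C/COC(C)=O | intermediate
5 | (2E,4S)-4-[(tert-butyldimethylsilyl)oxy]-3-methylhept-2-en-6-yn-1-ol | C#CC[C@H](O[Si](C)(C)C(C)(C)C)/C(C)=C/CO | intermediate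
6 | (2E,4S)-4-[(tert-butyldimethylsilyl)oxy]-3-methyloct-2-en-6-yn-1-ol | CC#CC[C@H](O[Si](C)(C)C(C)(C)C)/C(C)=C/CO | intermediate
7 | (2E,4S,6E)-4-[(tert-butyldimethylsilyl)oxy]-7-iodo-3-methylocta-2,6-dien-1-ol | C/C(I)=C\C[C@H](O[Si](C)(C)C(C)(C)C)/C(C)=C/CO | intermediate
8 | (2E,4S,6E)-4-[(tert-butyldimethylsilyl)oxy]-7-iodo-3-methylocta-2,6-dienal | C/C(I)=C\C[C@H](O[Si](C)(C)C(C)(C)C)/C(C)=C/C=O | intermediate
9 | tert-butyldimethyl(prop-2-yn-1-yloxy)silane | C#CCO[Si](C)(C)C(C)(C)C | starting material
10 | (4R,5E,7S,9E)-1,7-bis[(tert-butyldimethylsilyl)oxy]-10-iodo-6-methylundeca-5,9-dien-2-yn-4-ol | C/C(I)=C\C[C@H](O[Si](C)(C)C(C)(C)C)/C(C)=C/[C@@H](O)C#CCO[Si](C)(C)C(C)(C)C | intermediate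
11 | alkenylmagnesium chelate, not isolated: 2,5-dihydro-1,2-oxamagnesole in which Mg bridges the C6 oxygen and C11, with the vinyl group on C7, CH2OTBS on C11 and the (R)-C6 side chain of 10 | C/C(I)=C\C[C@H](O[Si](C)(C)C(C)(C)C)/C(C)=C/[C@H]1O[Mg]C(CO[Si](C)(C)C(C)(C)C)=C1C=C | intermediate
12 | magnesium carboxylate, not isolated: magnesium salt of the (Z)-4-oxido-3-vinyl-2-(TBSO-methyl)alk-2-enoate formed from 11 and CO2 (C6 oxygen and carboxylate cis) | C/C(I)=C\C[C@H](O[Si](C)(C)C(C)(C)C)/C(C)=C/[C@@H]([O-])/C(C=C)=C(/CO[Si](C)(C)C(C)(C)C)C(=O)[O-].[Mg+2] | intermediate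
13 | (5R)-3-{[(tert-butyldimethylsilyl)oxy]methyl}-5-[(1E,3S,5E)-3-[(tert-butyldimethylsilyl)oxy]-6-iodo-2-methylhepta-1,5-dien-1-yl]-4-vinylfuran-2(5H)-one | C/C(I)=C\C[C@H](O[Si](C)(C)C(C)(C)C)/C(C)=C/[C@H]1OC(=O)C(CO[Si](C)(C)C(C)(C)C)=C1C=C | intermediate
14 | B-alkyl-9-BBN borane, not isolated: 13 in which the vinyl group has become a 2-(9-borabicyclo[3.3.1]nonan-9-yl)ethyl group | C/C(I)=C\C[C@H](O[Si](C)(C)C(C)(C)C)/C(C)=C/[C@H]1OC(=O)C(CO[Si](C)(C)C(C)(C)C)=C1CCB1C2CCCC1CCC2 | intermediate
15 | (6E,9S,10E,11aR)-9-[(tert-butyldimethylsilyl)oxy]-3-{[(tert-butyldimethylsilyl)oxy]methyl}-6,10-dimethyl-5,8,9,11a-tetrahydrocyclodeca[b]furan-2(4H)-one (bis-TBS ether of (3S,6R)-3,13-dihydroxygermacra-1(10)E,4E,7(11)-trien-12,6-olide) | CC(C)(C)[Si](C)(C)OCC1=C2CC/C(C)=C/C[C@H](O[Si](C)(C)C(C)(C)C)/C(C)=C/[C@H]2OC1=O | intermediate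
16 | (6E,9S,10E,11aR)-9-hydroxy-3-(hydroxymethyl)-6,10-dimethyl-5,8,9,11a-tetrahydrocyclodeca[b]furan-2(4H)-one | OCC1=C2CC/C(C)=C/C[C@H](O)/C(C)=C/[C@H]2OC1=O | intermediate
17 | (6E,9S,10E,11aR)-9-acetoxy-3-(acetoxymethyl)-6,10-dimethyl-5,8,9,11a-tetrahydrocyclodeca[b]furan-2(4H)-one | CC(=O)OCC1=C2CC/C(C)=C/C[C@H](OC(C)=O)/C(C)=C/[C@H]2OC1=O | intermediate
18 | (1R,3S,6R,10R)-3,13-diacetoxy-1,10-epoxygermacra-4E,7(11)-dien-12,6-olide | CC(=O)OCC1=C2CC[C@@]3(C)O[C@@H]3C[C@H](OC(C)=O)/C(C)=C/[C@H]2OC1=O | target

**Summary**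

Total step count: 12. Longest linear sequence: 12 steps (from 1).

Steps most likely to fail:

Step 9. The electron-poor vinyl group may be hydroborated slowly or suffer hydride delivery to C9 (conjugate reduction), and the alkylpalladium intermediate may oligomerise instead of closing the strained ring. The fallback inverts the polarity at the same bond and needs no borane. It sets out from 13 and comes back at 15 in one operation, an intramolecular reductive Heck reaction (Pd(OAc)2, HCO2Na, Bu4NCl, Et3N, DMF, 60 °C, 1 mM). The alkenylpalladium iodide formed at C10 adds to the electron-poor vinyl terminus C9, and the resulting palladium dienolate is reduced by formate and brought into conjugation by the amine.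

Step 8. The alkenylmagnesium chelate may lose silyloxide by β-elimination to an allene, and the alkenyl iodide may undergo iodine–magnesium exchange during prolonged heating. The fallback avoids any alkenylmagnesium species; it sets out from 8 and comes back at 13.
- Zinc–ProPhenol alkynylation of 8 with methyl propiolate (Me2Zn, toluene) would give methyl (4R,5E,7S,9E)-7-[(tert-butyldimethylsilyl)oxy]-4-hydroxy-10-iodo-6-methylundeca-5,9-dien-2-ynoate F1.
- Syn-carbocupration of F1 with (CH2=CH)2CuLi at −78 °C, quenching with I2 and lactonisation would give (5R)-5-[(1E,3S,5E)-3-[(tert-butyldimethylsilyl)oxy]-6-iodo-2-methylhepta-1,5-dien-1-yl]-3-iodo-4-vinylfuran-2(5H)-one F2.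
- Stille coupling of F2 with Bu3SnCH2OH (Pd2(dba)3, AsPh3, NMP, rt), expected to be selective for the electron-poor C11–I bond, would give (5R)-5-[(1E,3S,5E)-3-[(tert-butyldimethylsilyl)oxy]-6-iodo-2-methylhepta-1,5-dien-1-yl]-3-(hydroxymethyl)-4-vinylfuran-2(5H)-one F3.
- Silylation of F3 (TBSCl, imidazole) would return 13.

Step 12. Facial selectivity may be poor if the ring populates a conformer with C14 on the opposite face, and C4=C5 may be oxidised competitively. The fallback replaces substrate control by reagent control. It sets out from 17 and comes back at 18 by Shi epoxidation (D-fructose-derived ketone catalyst, Oxone (2KHSO5·KHSO4·K2SO4), K2CO3 buffer pH 10.5, MeCN–dimethoxymethane–H2O, 0 °C). The dioxirane is expected to select the (1R,10R) face of the electron-rich (E)-trisubstituted alkene through its spiro transition state.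

Further compounds
F0 | step 9 | none | none
F1 | step 8 | methyl (4R,5E,7S,9E)-7-[(tert-butyldimethylsilyl)oxy]-4-hydroxy-10-iodo-6-methylundeca-5,9-dien-2-ynoate | C/C(I)=C\C[C@H](O[Si](C)(C)C(C)(C)C)/C(C)=C/[C@@H](O)C#CC(=O)OC
F2 | step 8 | (5R)-5-[(1E,3S,5E)-3-[(tert-butyldimethylsilyl)oxy]-6-iodo-2-methylhepta-1,5-dien-1-yl]-3-iodo-4-vinylfuran-2(5H)-one | C/C(I)=C\C[C@H](O[Si](C)(C)C(C)(C)C)/C(C)=C/[C@H]1OC(=O)C(I)=C1C=C
F3 | step 8 | (5R)-5-[(1E,3S,5E)-3-[(tert-butyldimethylsilyl)oxy]-6-iodo-2-methylhepta-1,5-dien-1-yl]-3-(hydroxymethyl)-4-vinylfuran-2(5H)-one | C/C(I)=C\C[C@H](O[Si](C)(C)C(C)(C)C)/C(C)=C/[C@H]1OC(=O)C(CO)=C1C=C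
F0 | step 12 | none | none
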